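The vessel was closed, stirred and held at constant volume and temperature, and I started from these charges and readings.

| flask | substrate | first nucleophile | second nucleophile | protic impurity | remark | time |
|---|---|---|---|---|---|---|
| alpha | 0.025 M | 0.060 M | 0.030 M | 0.025 M | run made earlier |  |
| delta | 0.038 M | 0.060 M | 0.030 M | 0.025 M | run made earlier |  |
| flask | 0.050 M | 0.0600 M | 0.0300 M | 0.0250 M |  | 2.5 h |

| run | time / min | target / % | isomer of the product / % | solvolysis product / % |
|---|---|---|---|---|
| alpha | 15.0 | 1.8 | 0.2 | 1.1 |
| alpha | 40.0 | 5.3 | 0.4 | 3.3 |
| alpha | 80.0 | 11.2 | 0.9 | 6.4 |
| alpha | 120 | 16.1 | 2.5 | 11.0 |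
| delta | 10.0 | 0.4 | 0.2 | 1.7 |
| delta | 20.0 | 1.9 | 0.4 | 1.7 |
| delta | 50.0 | 7.5 | 0 | 4.0 |
| delta | 120 | 16.6 | 2.4 | 9.8 |

(scatter of a reading: 0.5 percentage points)



1. amount of target in the flask at 2.5 h, in percent of the substrate charged
2. amount of isomer of the product in the flask at 2.5 h, in percent of the substrate charged
3. amount of solvolysis product in the flask at 2.5 h, in percent of the substrate charged
4. concentration of second nucleophile at 2.5 h, in M

One thing looked wrong at first: the delta run held more substrate than the alpha run, 0.038 M against 0.025 M, yet at 120 min its target stood at 16.6% of the charge against 16.1%. A percentage that ignores the charge is what a first-order start gives, so I took the substrate to feed the products by a step of its own, with the products differing by their shares of that stream. The isomer appeared late, so I counted it with the target, and I defined S, the branching ratio (a selectivity factor), as target plus isomer over solvolysis product. I pooled both runs at 120 min and scaled their summed products in proportion to time, which was my own assumption.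

S = 1.81

total at 2.5 h = 36.5%

solvolysis product = total / (1 + S) = 13.0%

target + isomer = 23.5%

The readings hold no column for [second nucleophile], so I made no figure of my own for it.

The forecast, noting that “The role of the second nucleophile is unobserved”, gave 20% of target, 3.6% of isomer, 12.7% of solvolysis product, a little less than mine, and 0.025 M for [second nucleophile].

The flask gave 20.5%, 3.20%, 14.5% and 0.00151 M.

    substrate → intermediate (k = 0.00670 min⁻¹)
    first nucleophile + intermediate → target (k = 1.00 M⁻¹ min⁻¹)
    second nucleophile + intermediate → other capture product (k = 6.60 M⁻¹ min⁻¹)
    intermediate → solvolysis product (k = 0.0330 min⁻¹)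
    second nucleophile + protic impurity → quenched reagent (k = 0.910 M⁻¹ min⁻¹)
    target ⇌ isomer of the product (K = 2.10, k = 0.00210 min⁻¹)

In this flask S came to 1.63 at 2.5 h, where the two earlier runs had read 1.81 at 120 min, with 80% of the first nucleophile left and 5.0% of the second. The neighbour charged with 0.12 M of second nucleophile made 4.93% of target beside 53.9% of other capture product, yet its S was 1.77. The flask had not come to rest at 2.5 h, with 37% of its substrate left: by 25.0 h the substrate stood at 0%, the isomer had gained 27 percentage points, the solvolysis product 17 points, and the target had lost 5.3 points.

The runs come from a simulation for substances that don't exist; the scatter is artificial.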